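**Retrosynthetic overview**
1. Target 24 ⇒ hexa-allyl precursor 23 (five aryl allyl ethers, one allyl ester), unmasked last by allyl transfer with zerovalent palladium; the methyl ester is never touched.
2. 23 ⇒ (E)-cinnamate C=C by Horner–Wadsworth–Emmons olefination of aldehyde 13 with phosphonoacetate 22 of allyl-protected (R)-danshensu (stereocentre from methyl (R)-glycidate).
3. 13 ⇒ key C–C bond: intermolecular aldol of the lithium enolate of aryloxyacetate 8 with 3,4-bis(allyloxy)benzaldehyde 2, then E1cB dehydration to the (Z)-enol ether.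
4. 8 and 2 ⇒ 3,4-dihydroxybenzaldehyde 1, using the regioselective chemistry of its 4-OH group.
5. No ring is formed; all three benzene rings come from the starting materials.

Assumption: methyl (R)-glycidate (methyl (2R)-oxirane-2-carboxylate) is bought as a chiral-pool material; allyl = prop-2-en-1-yl throughout.

**Route**

Step 1
Reactants: 1 3,4-dihydroxybenzaldehyde
Product: 2 3,4-bis(allyloxy)benzaldehyde
Conditions: allyl bromide (2.5 equiv), K2CO3 (3 equiv), DMF, 60 °C
Reagents that add atoms: allyl bromide, C=CCBr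
Why: Williamson ether synthesis; both phenoxides are alkylated cleanly by the reactive allylic halide.

Step 2
Reactants: 1 3,4-dihydroxybenzaldehyde
Product: 3 3-hydroxy-4-[(4-methoxybenzyl)oxy]benzaldehyde
Conditions: 4-methoxybenzyl chloride (1.2 equiv), NaHCO3 (1.5 equiv), NaI (0.3 equiv), DMF, 40 °C
Reagents that add atoms: 4-methoxybenzyl chloride, COc1ccc(CCl)cc1
Why: Regioselective Williamson etherification, because NaHCO3 deprotonates only the more acidic 4-OH (para to the formyl group).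

Step 3
Reactants: 3 3-hydroxy-4-[(4-methoxybenzyl)oxy]benzaldehyde
Product: 4 3-(allyloxy)-4-[(4-methoxybenzyl)oxy]benzaldehyde
Conditions: allyl bromide (1.3 equiv), K2CO3 (1.5 equiv), DMF, rt
Reagents that add atoms: allyl bromide, C=CCBr
Why: Williamson ether synthesis on the only remaining phenol.

Step 4
Reactants: 4 3-(allyloxy)-4-[(4-methoxybenzyl)oxy]benzaldehyde
Product: 5 3-(allyloxy)-4-hydroxybenzaldehyde
Conditions: TFA (10% v/v), anisole (5 equiv), CH2Cl2, 0 °C
Reagents that add atoms: none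
Why: Acidolysis of the 4-methoxybenzyl ether with Friedel–Crafts trapping of the benzyl cation by anisole; the allyl ether and the aldehyde are inert to dilute TFA.

Step 5
Reactants: 5 3-(allyloxy)-4-hydroxybenzaldehyde; 6 methyl bromoacetate
Product: 7 methyl 2-[2-(allyloxy)-4-formylphenoxy]acetate
Conditions: K2CO3 (1.5 equiv), acetone, reflux
Reagents that add atoms: none
Why: Williamson ether synthesis of the acidic 4-phenol with an activated α-halo ester.

Step 6
Reactants: 7 methyl 2-[2-(allyloxy)-4-formylphenoxy]acetate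
Product: 8 methyl 2-[2-(allyloxy)-4-(dimethoxymethyl)phenoxy]acetate
Conditions: HC(OMe)3 (3 equiv), MeOH, p-TsOH·H2O (2 mol%), rt; then Et3N
Reagents that add atoms: trimethyl orthoformate, COC(OC)OC
Why: Acid-catalysed acetalisation masks the formyl group against the ester enolate of the next step; methanol as solvent cannot scramble the methyl ester.

Step 7
Reactants: 8 methyl 2-[2-(allyloxy)-4-(dimethoxymethyl)phenoxy]acetate; 2 3,4-bis(allyloxy)benzaldehyde
Product: 10 methyl 2-[2-(allyloxy)-4-(dimethoxymethyl)phenoxy]-3-[3,4-bis(allyloxy)phenyl]-3-hydroxypropanoate (racemic syn/anti mixture), via lithium enolate 9 (not isolated)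
Conditions: LiN(iPr)2 (1.1 equiv), THF, −78 °C, 30 min; then 2 (1.05 equiv), −78 °C, 1 h; aq. NH4Cl at −78 °C
Reagents that add atoms: none
Why: Intermolecular aldol addition of a preformed aryloxyacetate lithium enolate to a non-enolisable aldehyde; both new stereocentres are erased in step 8, so the diastereomer ratio does not matter.

Step 8
Reactants: 10 methyl 2-[2-(allyloxy)-4-(dimethoxymethyl)phenoxy]-3-[3,4-bis(allyloxy)phenyl]-3-hydroxypropanoate
Product: 12 methyl (Z)-2-[2-(allyloxy)-4-(dimethoxymethyl)phenoxy]-3-[3,4-bis(allyloxy)phenyl]acrylate, via benzylic mesylate 11 (not isolated)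
Conditions: MsCl (1.5 equiv), Et3N (3 equiv), CH2Cl2, 0 °C; then DBU (3 equiv), 0 °C → rt
Reagents that add atoms: none
Why: Mesylation followed by E1cB elimination through the stabilised ester enolate gives the thermodynamically preferred (Z)-enol ether (aryl trans to the ester); the minor (E)-isomer is removed by chromatography at 13.

Step 9
Reactants: 12 methyl (Z)-2-[2-(allyloxy)-4-(dimethoxymethyl)phenoxy]-3-[3,4-bis(allyloxy)phenyl]acrylate
Product: 13 methyl (Z)-2-[2-(allyloxy)-4-formylphenoxy]-3-[3,4-bis(allyloxy)phenyl]acrylate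
Conditions: 1 M aq. HCl, THF, rt, 30 min
Reagents that add atoms: water, O
Why: Acetal hydrolysis of a very labile 4-alkoxybenzaldehyde dimethyl acetal; the ester-conjugated aryl enol ether is far too electron-poor to hydrolyse under these conditions.

Step 10
Reactants: 14 4-bromocatechol
Product: 15 1,2-bis(allyloxy)-4-bromobenzene
Conditions: allyl bromide (2.5 equiv), K2CO3 (3 equiv), acetone, reflux
Reagents that add atoms: allyl bromide, C=CCBr
Why: Williamson ether synthesis of both phenols.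

Step 11
Reactants: 15 1,2-bis(allyloxy)-4-bromobenzene; 16 methyl (R)-glycidate
Product: 18 methyl (R)-3-[3,4-bis(allyloxy)phenyl]-2-hydroxypropanoate, via arylmagnesium bromide 17 (not isolated)
Conditions: 15 (1.4 equiv), Mg, I2 (cat.), THF, 45 °C; then CuBr·SMe2 (10 mol%), 16, THF, −40 → −20 °C; cold 1 M HCl
Reagents that add atoms: none
Why: Copper-catalysed Grignard (cuprate) SN2 opening of the epoxide at its unsubstituted C3; the C2 stereocentre of the glycidate is not touched, so (R)-glycidate gives the (R)-2-hydroxy ester.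

Step 12
Reactants: 18 methyl (R)-3-[3,4-bis(allyloxy)phenyl]-2-hydroxypropanoate
Product: 19 (R)-3-[3,4-bis(allyloxy)phenyl]-2-hydroxypropanoic acid
Conditions: LiOH·H2O (2 equiv), THF/H2O (3:1), 0 °C → rt; then 1 M HCl to pH 2
Reagents that add atoms: lithium hydroxide, [Li+].[OH-]
Why: Saponification of an α-hydroxy ester, which proceeds without racemisation under these mild conditions.

Step 13
Reactants: 19 (R)-3-[3,4-bis(allyloxy)phenyl]-2-hydroxypropanoic acid
Product: 20 allyl (R)-3-[3,4-bis(allyloxy)phenyl]-2-hydroxypropanoate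
Conditions: allyl bromide (1.2 equiv), KHCO3 (1.5 equiv), DMF, rt
Reagents that add atoms: allyl bromide, C=CCBr
Why: Carboxylate O-alkylation; the weak base leaves the secondary alcohol and the stereocentre alone.

Step 14
Reactants: 20 allyl (R)-3-[3,4-bis(allyloxy)phenyl]-2-hydroxypropanoate; 21 (diethoxyphosphoryl)acetic acid
Product: 22 allyl (R)-3-[3,4-bis(allyloxy)phenyl]-2-{[(diethoxyphosphoryl)acetyl]oxy}propanoate
Conditions: DCC (1.3 equiv), DMAP (10 mol%), CH2Cl2, 0 °C → rt
Reagents that add atoms: none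
Why: Steglich esterification acylates the alcohol oxygen, so the C–O bond at the stereocentre is not broken and the (R)-configuration is retained.

Step 15
Reactants: 13 methyl (Z)-2-[2-(allyloxy)-4-formylphenoxy]-3-[3,4-bis(allyloxy)phenyl]acrylate; 22 allyl (R)-3-[3,4-bis(allyloxy)phenyl]-2-{[(diethoxyphosphoryl)acetyl]oxy}propanoate
Product: 23 allyl (R)-2-{[(E)-3-(3-(allyloxy)-4-{[(Z)-1-(3,4-bis(allyloxy)phenyl)-3-methoxy-3-oxoprop-1-en-2-yl]oxy}phenyl)acryloyl]oxy}-3-[3,4-bis(allyloxy)phenyl]propanoate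
Conditions: LiCl (1.5 equiv), iPr2NEt (1.3 equiv), MeCN, rt
Reagents that add atoms: none
Why: Horner–Wadsworth–Emmons olefination under Masamune–Roush conditions gives the (E)-cinnamate from a stabilised phosphonate, and the weak amine base spares the lactate stereocentre and both esters.

Step 16
Reactants: 23 allyl (R)-2-{[(E)-3-(3-(allyloxy)-4-{[(Z)-1-(3,4-bis(allyloxy)phenyl)-3-methoxy-3-oxoprop-1-en-2-yl]oxy}phenyl)acryloyl]oxy}-3-[3,4-bis(allyloxy)phenyl]propanoate
Product: 24 (R)-3-(3,4-dihydroxyphenyl)-2-{[(E)-3-(4-{[(Z)-1-(3,4-dihydroxyphenyl)-3-methoxy-3-oxoprop-1-en-2-yl]oxy}-3-hydroxyphenyl)acryloyl]oxy}propanoic acid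
Conditions: Pd(PPh3)4 (10 mol%), morpholine (15 equiv), degassed THF, rt, argon; then 1 M HCl to pH 2–3; reversed-phase chromatography
Reagents that add atoms: none
Why: Tsuji–Trost deallylation, in which zerovalent palladium ionises the allyl ester and the five aryl allyl ethers and morpholine traps the allyl groups; the methyl ester, the cinnamate ester, both alkenes and the stereocentre are untouched.

**Compound list**
1 | 3,4-dihydroxybenzaldehyde | O=Cc1ccc(O)c(O)c1 | starting material
2 | 3,4-bis(allyloxy)benzaldehyde | C=CCOc1ccc(C=O)cc1OCC=C | intermediate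
3 | 3-hydroxy-4-[(4-methoxybenzyl)oxy]benzaldehyde | COc1ccc(COc2ccc(C=O)cc2O)cc1 | intermediate
4 | 3-(allyloxy)-4-[(4-methoxybenzyl)oxy]benzaldehyde | COc1ccc(COc2ccc(C=O)cc2OCC=C)cc1 | intermediate
5 | 3-(allyloxy)-4-hydroxybenzaldehyde | O=Cc1ccc(O)c(OCC=C)c1 | intermediate
6 | methyl bromoacetate | COC(=O)CBr | starting material
7 | methyl 2-[2-(allyloxy)-4-formylphenoxy]acetate | COC(=O)COc1ccc(C=O)cc1OCC=C | intermediate
8 | methyl 2-[2-(allyloxy)-4-(dimethoxymethyl)phenoxy]acetate | COC(=O)COc1ccc(C(OC)OC)cc1OCC=C | intermediate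
9 | lithium enolate of 8 | [Li+].COC([O-])=COc1ccc(C(OC)OC)cc1OCC=C | intermediate
10 | methyl 2-[2-(allyloxy)-4-(dimethoxymethyl)phenoxy]-3-[3,4-bis(allyloxy)phenyl]-3-hydroxypropanoate (racemic syn/anti mixture) | COC(=O)C(Oc1ccc(C(OC)OC)cc1OCC=C)C(O)c1ccc(OCC=C)c(OCC=C)c1 | intermediate
11 | methyl 2-[2-(allyloxy)-4-(dimethoxymethyl)phenoxy]-3-[3,4-bis(allyloxy)phenyl]-3-[(methylsulfonyl)oxy]propanoate | COC(=O)C(Oc1ccc(C(OC)OC)cc1OCC=C)C(OS(C)(=O)=O)c1ccc(OCC=C)c(OCC=C)c1 | intermediate
12 | methyl (Z)-2-[2-(allyloxy)-4-(dimethoxymethyl)phenoxy]-3-[3,4-bis(allyloxy)phenyl]acrylate | COC(=O)/C(=C/c1ccc(OCC=C)c(OCC=C)c1)Oc1ccc(C(OC)OC)cc1OCC=C | intermediate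
13 | methyl (Z)-2-[2-(allyloxy)-4-formylphenoxy]-3-[3,4-bis(allyloxy)phenyl]acrylate | COC(=O)/C(=C/c1ccc(OCC=C)c(OCC=C)c1)Oc1ccc(C=O)cc1OCC=C | intermediate
14 | 4-bromocatechol (4-bromobenzene-1,2-diol) | Oc1ccc(Br)cc1O | starting material
15 | 1,2-bis(allyloxy)-4-bromobenzene | C=CCOc1ccc(Br)cc1OCC=C | intermediate
16 | methyl (R)-glycidate | COC(=O)[C@H]1CO1 | starting material
17 | [3,4-bis(allyloxy)phenyl]magnesium bromide | C=CCOc1ccc([Mg]Br)cc1OCC=C | intermediate
18 | methyl (R)-3-[3,4-bis(allyloxy)phenyl]-2-hydroxypropanoate | COC(=O)[C@H](O)Cc1ccc(OCC=C)c(OCC=C)c1 | intermediate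
19 | (R)-3-[3,4-bis(allyloxy)phenyl]-2-hydroxypropanoic acid | OC(=O)[C@H](O)Cc1ccc(OCC=C)c(OCC=C)c1 | intermediate
20 | allyl (R)-3-[3,4-bis(allyloxy)phenyl]-2-hydroxypropanoate | C=CCOC(=O)[C@H](O)Cc1ccc(OCC=C)c(OCC=C)c1 | intermediate
21 | (diethoxyphosphoryl)acetic acid | CCOP(=O)(CC(=O)O)OCC | starting material
22 | allyl (R)-3-[3,4-bis(allyloxy)phenyl]-2-{[(diethoxyphosphoryl)acetyl]oxy}propanoate | C=CCOC(=O)[C@H](OC(=O)CP(=O)(OCC)OCC)Cc1ccc(OCC=C)c(OCC=C)c1 | intermediate
23 | allyl (R)-2-{[(E)-3-(3-(allyloxy)-4-{[(Z)-1-(3,4-bis(allyloxy)phenyl)-3-methoxy-3-oxoprop-1-en-2-yl]oxy}phenyl)acryloyl]oxy}-3-[3,4-bis(allyloxy)phenyl]propanoate | COC(=O)/C(=C/c1ccc(OCC=C)c(OCC=C)c1)Oc1ccc(/C=C/C(=O)O[C@H](Cc2ccc(OCC=C)c(OCC=C)c2)C(=O)OCC=C)cc1OCC=C | intermediate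
24 | (R)-3-(3,4-dihydroxyphenyl)-2-{[(E)-3-(4-{[(Z)-1-(3,4-dihydroxyphenyl)-3-methoxy-3-oxoprop-1-en-2-yl]oxy}-3-hydroxyphenyl)acryloyl]oxy}propanoic acid | COC(=O)/C(=C/c1ccc(O)c(O)c1)Oc1ccc(/C=C/C(=O)O[C@H](Cc2ccc(O)c(O)c2)C(=O)O)cc1O | target

**Step count**
Total: 16 steps. Longest linear sequence: 10 steps (1 → 3 → 4 → 5 → 7 → 8 → 10 → 12 → 13 → 23 → 24; steps 2–9, 15, 16).

**Three steps most likely to fail, with fallbacks**

Step 11 (aryl cuprate opening of the glycidate). The Grignard reagent may attack the methyl ester or give bromohydrin instead of clean C3 opening. The fallback drops the epoxide and takes the stereocentre from an amino acid with a later inversion. It sets out from 21 and comes back at 22, bypassing 14–20. Bought L-DOPA is diazotised (NaNO2, 1 M H2SO4, 0 °C → rt; net retention through the α-lactone) to (S)-3-(3,4-dihydroxyphenyl)-2-hydroxypropanoic acid F1. Allyl bromide and K2CO3 in DMF then alkylate both phenols and the carboxylate to give allyl (S)-3-[3,4-bis(allyloxy)phenyl]-2-hydroxypropanoate F2. Mitsunobu esterification of F2 with 21 (PPh3, DIAD, THF, 0 °C) inverts the carbinol carbon and delivers the (R)-phosphonoacetate 22.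

Step 15 (Horner–Wadsworth–Emmons coupling). The electron-rich aldehyde may react sluggishly, and a stronger base would endanger the lactate stereocentre. The fallback separates C=C formation from ester formation. It sets out from 13 and comes back at 23. Knoevenagel–Doebner condensation of 13 with malonic acid (pyridine, cat. piperidine, 80 °C) gives (E)-3-[3-(allyloxy)-4-({(Z)-1-[3,4-bis(allyloxy)phenyl]-3-methoxy-3-oxoprop-1-en-2-yl}oxy)phenyl]acrylic acid F3. Steglich esterification of F3 with alcohol 20 (DCC, DMAP, CH2Cl2, 0 °C) gives 23; step 14 is then not needed.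

Step 16 (six-fold deallylation). The aryl allyl ethers may be cleaved incompletely, and the catechol product is oxidation-prone under prolonged treatment with amine and palladium. The fallback removes the aryl ethers by alkene isomerisation and enol ether hydrolysis instead of allyl transfer. It sets out from 23 and comes back at 24. Brief treatment with Pd(PPh3)4 (2 mol%) and morpholine (1.5 equiv) in THF at 0 °C cleaves only the much more reactive allyl ester. This gives (R)-2-{[(E)-3-(3-(allyloxy)-4-{[(Z)-1-(3,4-bis(allyloxy)phenyl)-3-methoxy-3-oxoprop-1-en-2-yl]oxy}phenyl)acryloyl]oxy}-3-[3,4-bis(allyloxy)phenyl]propanoic acid F4. [Ir(cod)(PMePh2)2]PF6 (activated with H2, then degassed; THF, rt) isomerises the five allyl ethers to the penta-(E)-prop-1-enyl ether acid F5. Dilute HCl in acetone/water (rt to 40 °C) hydrolyses these simple enol ethers to 24; the ester-conjugated aryloxyacrylate is not affected.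

**Further compounds**
F1 | step 11 | (S)-3-(3,4-dihydroxyphenyl)-2-hydroxypropanoic acid | OC(=O)[C@@H](O)Cc1ccc(O)c(O)c1
F2 | step 11 | allyl (S)-3-[3,4-bis(allyloxy)phenyl]-2-hydroxypropanoate | C=CCOC(=O)[C@@H](O)Cc1ccc(OCC=C)c(OCC=C)c1
F3 | step 15 | (E)-3-[3-(allyloxy)-4-({(Z)-1-[3,4-bis(allyloxy)phenyl]-3-methoxy-3-oxoprop-1-en-2-yl}oxy)phenyl]acrylic acid | COC(=O)/C(=C/c1ccc(OCC=C)c(OCC=C)c1)Oc1ccc(/C=C/C(=O)O)cc1OCC=C
F4 | step 16 | (R)-2-{[(E)-3-(3-(allyloxy)-4-{[(Z)-1-(3,4-bis(allyloxy)phenyl)-3-methoxy-3-oxoprop-1-en-2-yl]oxy}phenyl)acryloyl]oxy}-3-[3,4-bis(allyloxy)phenyl]propanoic acid | COC(=O)/C(=C/c1ccc(OCC=C)c(OCC=C)c1)Oc1ccc(/C=C/C(=O)O[C@H](Cc2ccc(OCC=C)c(OCC=C)c2)C(=O)O)cc1OCC=C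
F5 | step 16 | penta-(E)-prop-1-enyl ether analogue of F4 | COC(=O)/C(=C/c1ccc(O/C=C/C)c(O/C=C/C)c1)Oc1ccc(/C=C/C(=O)O[C@H](Cc2ccc(O/C=C/C)c(O/C=C/C)c2)C(=O)O)cc1O/C=C/C
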